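**Retrosynthetic overview**

1. Artoflavanone ⇒ its 7-O-desmethyl compound; the last step methylates the only phenol that is not hydrogen-bonded to the C4 carbonyl.
2. 7-O-Desmethyl flavanone ⇒ an open-chain (S)-δ-hydroxy tetracarbonyl tert-butyl ester; rings C and A close in one flask (O1–C8a by cyclodehydration, then C4a–C5 through an acylketene).
3. Open chain ⇒ prenylated triketide ester (trianion, C4a nucleophile) + (S)-β-hydroxy ester (C4 acyl donor); the stereocentre comes from asymmetric transfer hydrogenation and its C–O bond is never broken afterwards.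
4. Triketide ester ⇒ tert-butyl acetoacetate + prenyl bromide + an acetyl donor; the prenyl group is placed on the future C6 before ring A exists.
5. Ring order: ring B is bought, ring C forms first and ring A second, both in the same operation.

Assumption: atoms of open-chain precursors carry the flavanone numbers they end up with (O1, C2, C3, C4, C4a, C5 to C8, C8a), and all four starting materials are taken as catalogue chemicals.

**Route**

Step 1
Reactants: 1 tert-butyl acetoacetate; 2 prenyl bromide (1-bromo-3-methylbut-2-ene)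
Product: 3 tert-butyl 2-acetyl-5-methylhex-4-enoate (racemic)
Conditions: NaH (1.0 equiv), THF, 0 °C; then 2 (0.95 equiv), 0 °C to rt
Reagents that add atoms: none
Why: C-alkylation of a β-keto ester sodium enolate (acetoacetic ester alkylation, SN2 at the primary allylic bromide) puts the prenyl group on the carbon that becomes C6 before ring A exists, so its position is fixed, and the racemic stereocentre formed here is destroyed later.

Step 2
Reactants: 3 tert-butyl 2-acetyl-5-methylhex-4-enoate; 4 N-methoxy-N-methylacetamide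
Product: 6 tert-butyl 2-(3-methylbut-2-en-1-yl)-3,5-dioxohexanoate (racemic, keto–enol mixture), via dilithium dienediolate 5 (not isolated)
Conditions: LiN(iPr)2 (2.2 equiv), THF, −78 to 0 °C; then 4 (1.0 equiv), −78 to 0 °C; 1 M HCl
Reagents that add atoms: none
Why: γ-acylation of a Weiler-type β-keto ester dianion (crossed Claisen condensation) occurs at the more basic terminal carbon (future C8) to form the C8–C8a bond, and the Weinreb amide stops at the chelated tetrahedral adduct so neither over-addition nor proton quench of the dianion takes place.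

Step 3
Reactants: 7 ethyl 3-oxo-3-(3,4,5-trimethoxyphenyl)propanoate
Product: 8 ethyl (3S)-3-hydroxy-3-(3,4,5-trimethoxyphenyl)propanoate
Conditions: RuCl(p-cymene)[(S,S)-TsDPEN] (0.5 mol%), HCO2H/Et3N (5:2), 40 °C
Reagents that add atoms: none
Why: Noyori asymmetric transfer hydrogenation of an aryl ketone, in which the (S,S)-TsDPEN ligand delivers hydride to the same face as in acetophenone reductions and so sets the only stereocentre of the route (future C2) as S, with the ee upgradable by crystallisation.

Step 4
Reactants: 6 tert-butyl 2-(3-methylbut-2-en-1-yl)-3,5-dioxohexanoate; 8 ethyl (3S)-3-hydroxy-3-(3,4,5-trimethoxyphenyl)propanoate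
Product: 10 tert-butyl (9S)-9-hydroxy-2-(3-methylbut-2-en-1-yl)-3,5,7-trioxo-9-(3,4,5-trimethoxyphenyl)nonanoate (mixture of C2 epimers and enol forms), via trilithium trienetriolate 9 (not isolated)
Conditions: 6 (2.2 equiv), LiN(iPr)2 (6.6 equiv), THF, −78 to 0 °C; then 8 (1.0 equiv), −78 to −20 °C; 1 M HCl at −78 °C
Reagents that add atoms: none
Why: Harris-type acylation of a polycarbonyl polyanion by an ester (crossed Claisen condensation) takes place at the last-formed terminal carbanion (future C4a) to form the C4–C4a bond, the lithium β-alkoxide of 8 does not undergo retro-aldol cleavage at low temperature so the S stereocentre is carried through unchanged, and the bulky tert-butyl ester suppresses premature Claisen ring closure.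

Step 5
Reactants: 10 tert-butyl (9S)-9-hydroxy-2-(3-methylbut-2-en-1-yl)-3,5,7-trioxo-9-(3,4,5-trimethoxyphenyl)nonanoate
Product: 13 (2S)-5,7-dihydroxy-6-(3-methylbut-2-en-1-yl)-2-(3,4,5-trimethoxyphenyl)-2,3-dihydro-4H-chromen-4-one, via dihydropyranone ester 11 (not isolated), via acylketene 12 (not isolated)
Conditions: camphorsulfonic acid (5 mol%), 4 Å molecular sieves, toluene, 25 °C; then Et3N (10 mol%), o-xylene (0.005 M), 140 °C
Reagents that add atoms: none
Why: Proposed new method: a one-flask polyketide-type double annulation in which the C2 hydroxyl first adds to the C8a ketone and loses water to give the vinylogous ester 11 (ring C, with the C–O bond of the stereocentre untouched and hence S retained), after which the α-prenylated tert-butyl β-keto ester expels tert-butanol to give acylketene 12, whose enol is a dienylketene that forms the C4a–C5 bond by 6π-electrocyclisation (equivalently C-acylation of the nucleophilic α-carbon of the vinylogous ester) and enolises to ring A with the prenyl group locked between the two new oxygens, the closest known reaction types being acid-catalysed cyclodehydration of δ-hydroxy-β-diketones to 2,3-dihydro-4H-pyran-4-ones, thermal acylketene generation from tert-butyl β-keto esters with ketene-based aromatisation, and the dienylketene ring closure of the Danheiser benzannulation.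

Step 6
Reactants: 13 (2S)-5,7-dihydroxy-6-(3-methylbut-2-en-1-yl)-2-(3,4,5-trimethoxyphenyl)-2,3-dihydro-4H-chromen-4-one
Product: 14 artoflavanone, (2S)-5-hydroxy-7-methoxy-6-(3-methylbut-2-en-1-yl)-2-(3,4,5-trimethoxyphenyl)-2,3-dihydro-4H-chromen-4-one
Conditions: Me3SiCHN2 (1.5 equiv), MeOH/toluene (1:4), 0 °C to rt
Reagents that add atoms: trimethylsilyldiazomethane, C[Si](C)(C)C=[N+]=[N-]
Why: O-methylation of a phenol by a diazoalkane under neutral conditions is selective because the 5-hydroxyl is hydrogen-bonded to the C4 carbonyl and far less acidic than the free 7-hydroxyl, and the absence of base avoids ring opening to the chalcone so C2 stays S.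

**Compound list**

1 | tert-butyl acetoacetate | CC(=O)CC(=O)OC(C)(C)C | starting material
2 | prenyl bromide (1-bromo-3-methylbut-2-ene) | CC(C)=CCBr | starting material
3 | tert-butyl 2-acetyl-5-methylhex-4-enoate (racemic) | CC(=O)C(CC=C(C)C)C(=O)OC(C)(C)C | intermediate
4 | N-methoxy-N-methylacetamide | CC(=O)N(C)OC | starting material
5 | dilithium 1-tert-butoxy-2-(3-methylbut-2-en-1-yl)buta-1,3-diene-1,3-diolate | C=C([O-])C(CC=C(C)C)=C([O-])OC(C)(C)C.[Li+].[Li+] | intermediate
6 | tert-butyl 2-(3-methylbut-2-en-1-yl)-3,5-dioxohexanoate (racemic) | CC(=O)CC(=O)C(CC=C(C)C)C(=O)OC(C)(C)C | intermediate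
7 | ethyl 3-oxo-3-(3,4,5-trimethoxyphenyl)propanoate | CCOC(=O)CC(=O)c1cc(OC)c(OC)c(OC)c1 | starting material
8 | ethyl (3S)-3-hydroxy-3-(3,4,5-trimethoxyphenyl)propanoate | CCOC(=O)C[C@H](O)c1cc(OC)c(OC)c(OC)c1 | intermediate
9 | trilithium 1-tert-butoxy-2-(3-methylbut-2-en-1-yl)hexa-1,3,5-triene-1,3,5-triolate | C=C([O-])C=C([O-])C(CC=C(C)C)=C([O-])OC(C)(C)C.[Li+].[Li+].[Li+] | intermediate
10 | tert-butyl (9S)-9-hydroxy-2-(3-methylbut-2-en-1-yl)-3,5,7-trioxo-9-(3,4,5-trimethoxyphenyl)nonanoate (C2 epimers) | CC(C)=CCC(C(=O)OC(C)(C)C)C(=O)CC(=O)CC(=O)C[C@H](O)c1cc(OC)c(OC)c(OC)c1 | intermediate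
11 | tert-butyl 2-(3-methylbut-2-en-1-yl)-3-oxo-4-[(2S)-4-oxo-2-(3,4,5-trimethoxyphenyl)-3,4-dihydro-2H-pyran-6-yl]butanoate (C2 epimers) | CC(C)=CCC(C(=O)OC(C)(C)C)C(=O)CC1=CC(=O)C[C@@H](c2cc(OC)c(OC)c(OC)c2)O1 | intermediate
12 | 2-(3-methylbut-2-en-1-yl)-4-[(2S)-4-oxo-2-(3,4,5-trimethoxyphenyl)-3,4-dihydro-2H-pyran-6-yl]but-1-ene-1,3-dione (acylketene) | O=C=C(CC=C(C)C)C(=O)CC1=CC(=O)C[C@@H](c2cc(OC)c(OC)c(OC)c2)O1 | intermediate
13 | (2S)-5,7-dihydroxy-6-(3-methylbut-2-en-1-yl)-2-(3,4,5-trimethoxyphenyl)-2,3-dihydro-4H-chromen-4-one | CC(C)=CCc1c(O)cc2c(c1O)C(=O)C[C@@H](c1cc(OC)c(OC)c(OC)c1)O2 | intermediate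
14 | artoflavanone, (2S)-5-hydroxy-7-methoxy-6-(3-methylbut-2-en-1-yl)-2-(3,4,5-trimethoxyphenyl)-2,3-dihydro-4H-chromen-4-one | COc1cc2c(c(O)c1CC=C(C)C)C(=O)C[C@@H](c1cc(OC)c(OC)c(OC)c1)O2 | target

**Step count and risks**

Total step count: 6. Longest linear sequence: 5 (steps 1, 2, 4, 5, 6); step 3 is a one-step branch.

Most likely to fail, first: step 5. Loss of tert-butanol from the α-prenylated β-keto ester may be slower than loss of isobutene followed by decarboxylation, and the acylketene may oligomerise before it closes. The fallback sets out from 10 and comes back at 13. Only the acid stage is run and 11 is isolated. Treatment of 11 with acetone, (CF3CO)2O and CF3CO2H at 0 °C exchanges the tert-butyl ester for a dioxinone, giving (2S)-6-{[2,2-dimethyl-5-(3-methylbut-2-en-1-yl)-4-oxo-4H-1,3-dioxin-6-yl]methyl}-2-(3,4,5-trimethoxyphenyl)-2,3-dihydro-4H-pyran-4-one F1. This ketene source cannot decarboxylate and fragments at 100 to 110 °C in dilute toluene to the same acylketene 12, which closes to 13. The two ring closures are then separate operations.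

Second: step 4. The free alkoxide of 8 may quench the trianion, the ester may be enolised instead of attacked, and the more acidic product consumes base. The fallback sets out from 8 and comes back at 10. The alcohol is silylated (tert-butyldimethylsilyl chloride, imidazole, DMF) to ethyl (3S)-3-[(tert-butyldimethylsilyl)oxy]-3-(3,4,5-trimethoxyphenyl)propanoate F2. The ester is converted with MeNH(OMe)·HCl and iPrMgCl in THF at −20 °C into (3S)-3-[(tert-butyldimethylsilyl)oxy]-N-methoxy-N-methyl-3-(3,4,5-trimethoxyphenyl)propanamide F3. Addition of F3 to trianion 9 (1.2 equiv, −78 °C) stops at the chelated adduct and gives tert-butyl (9S)-9-[(tert-butyldimethylsilyl)oxy]-2-(3-methylbut-2-en-1-yl)-3,5,7-trioxo-9-(3,4,5-trimethoxyphenyl)nonanoate F4 after work-up. HF·pyridine in THF at 0 °C removes the silyl group and returns 10.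

Third: step 2. Dianion formation from an α-substituted acetoacetate can be incomplete, and proton transfer can compete with acylation. The fallback sets out from 3 and comes back at 6, replacing the dianion by a neutral silyl dienol ether. Me3SiCl and Et3N give tert-butyl 2-(3-methylbut-2-en-1-yl)-3-[(trimethylsilyl)oxy]but-2-enoate F5. LiN(iPr)2 followed by Me3SiCl gives the Chan-type diene 1-tert-butoxy-2-(3-methylbut-2-en-1-yl)-1,3-bis[(trimethylsilyl)oxy]buta-1,3-diene F6. Its terminal carbon is acylated by acetyl chloride in CH2Cl2 at −78 °C, and aqueous work-up returns 6.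

**Further compounds**

F1 | step 5 | (2S)-6-{[2,2-dimethyl-5-(3-methylbut-2-en-1-yl)-4-oxo-4H-1,3-dioxin-6-yl]methyl}-2-(3,4,5-trimethoxyphenyl)-2,3-dihydro-4H-pyran-4-one | CC(C)=CCC1=C(CC2=CC(=O)C[C@@H](c3cc(OC)c(OC)c(OC)c3)O2)OC(C)(C)OC1=O
F2 | step 4 | ethyl (3S)-3-[(tert-butyldimethylsilyl)oxy]-3-(3,4,5-trimethoxyphenyl)propanoate | CCOC(=O)C[C@H](O[Si](C)(C)C(C)(C)C)c1cc(OC)c(OC)c(OC)c1
F3 | step 4 | (3S)-3-[(tert-butyldimethylsilyl)oxy]-N-methoxy-N-methyl-3-(3,4,5-trimethoxyphenyl)propanamide | CON(C)C(=O)C[C@H](O[Si](C)(C)C(C)(C)C)c1cc(OC)c(OC)c(OC)c1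
F4 | step 4 | tert-butyl (9S)-9-[(tert-butyldimethylsilyl)oxy]-2-(3-methylbut-2-en-1-yl)-3,5,7-trioxo-9-(3,4,5-trimethoxyphenyl)nonanoate | CC(C)=CCC(C(=O)OC(C)(C)C)C(=O)CC(=O)CC(=O)C[C@H](O[Si](C)(C)C(C)(C)C)c1cc(OC)c(OC)c(OC)c1
F5 | step 2 | tert-butyl 2-(3-methylbut-2-en-1-yl)-3-[(trimethylsilyl)oxy]but-2-enoate | CC(O[Si](C)(C)C)=C(CC=C(C)C)C(=O)OC(C)(C)C
F6 | step 2 | 1-tert-butoxy-2-(3-methylbut-2-en-1-yl)-1,3-bis[(trimethylsilyl)oxy]buta-1,3-diene | C=C(O[Si](C)(C)C)C(CC=C(C)C)=C(OC(C)(C)C)O[Si](C)(C)C
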